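Retrosynthetic cuts: first the five O-protecting groups. Next the aryl ketone bond C1'–C(=O), giving a ring A aryllithium and the Weinreb amide of caffeic acid. Then C1''–C2'' and C3''–CH3 together, giving a ring A benzylic chloride, a terminal enyne and Me3Al. Last, C6''–C7'' (isopropenyl Grignard reagent on a pent-4-ynoic amide) and C3'–C1'' (formylation of a lithiated resorcinol bis-acetal).
Enabling feature: the E-trisubstituted alkene C2''=C3'' carries its methyl on C3'' and is separated from ring A carbon C3' only by the methylene C1''. This is the pattern produced by syn methyl–aluminium addition to a 1-alkyne followed by alkenyl–benzyl coupling. C3' sits between the two ring A oxygens, so C1'' can be placed there unambiguously.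
Forward order: no ring is formed, since both benzene rings are purchased. The C8 enyne and the benzylic chloride take four steps each and are joined in step 9. Ring A is then lithiated at C1' and acylated with the ring B cinnamoyl unit, and one acid step removes all protecting groups.
Stereochemistry: C6'' (R) comes from an oxazaborolidine-catalysed ketone reduction. The E geometry of C2''=C3'' comes from syn carbometalation and a coupling that retains geometry. The E enone alkene is carried in from caffeic acid.

Key step: step 9

Remark: the [C@H] descriptor at C6'' is read as R (OH > isopropenyl > CH2 > H). Primed locants follow chalcone usage: ring A is the resorcinol ring bearing the ketone at C1', ring B is the catechol ring, and the side chain is C1''–C8''.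

Step 1
Reactants: 1 pent-4-ynoic acid
Product: 2 N-methoxy-N-methylpent-4-ynamide
Conditions: MeNH(OMe)·HCl, EDC·HCl, Et3N, CH2Cl2, 0 °C → rt
Reagents that add atoms: N,O-dimethylhydroxylamine hydrochloride, CNOC.Cl
Why: Carbodiimide-mediated amide coupling of a simple acid with N,O-dimethylhydroxylamine is routine and leaves the terminal alkyne untouched.

Step 2
Reactants: 2 N-methoxy-N-methylpent-4-ynamide; 3 isopropenylmagnesium bromide
Product: 4 2-methylhept-1-en-6-yn-3-one
Conditions: 3 (2.3 equiv), THF, −78 → 0 °C; poured into cold 1 M aq. HCl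
Reagents that add atoms: isopropenylmagnesium bromide 3, C=C(C)[Mg]Br
Why: In this Weinreb ketone synthesis one equivalent of 3 is spent on the acidic alkyne C–H and a second adds to the amide, magnesium chelation by the N-methoxy group prevents over-addition, and the cold acidic quench keeps the released hydroxylamine protonated so that it cannot add to the new enone.

Step 3
Reactants: 4 2-methylhept-1-en-6-yn-3-one
Product: 5 (R)-2-methylhept-1-en-6-yn-3-ol
Conditions: (S)-1-methyl-3,3-diphenyltetrahydro-1H,3H-pyrrolo[1,2-c][1,3,2]oxazaborole (0.15 equiv), catecholborane (1.8 equiv), toluene, −78 °C; aq. NaOH work-up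
Reagents that add atoms: none
Why: In this Corey–Bakshi–Shibata reduction the ketone oxygen binds the ring boron anti to the bulkier, branched sp2 isopropenyl group, so the borane held on nitrogen should deliver hydride to the Si face and set C6'' as R (the sense in which this (S)-catalyst converts acetophenone into the (R)-alcohol), while catecholborane at −78 °C does not hydroborate the alkyne or the alkene.

Step 4
Reactants: 5 (R)-2-methylhept-1-en-6-yn-3-ol
Product: 6 (R)-tert-butyldimethyl[(2-methylhept-1-en-6-yn-3-yl)oxy]silane
Conditions: TBSCl, imidazole, DMF, rt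
Reagents that add atoms: tert-butyldimethylsilyl chloride, CC(C)(C)[Si](C)(C)Cl
Why: Imidazole-promoted silylation occurs at oxygen without touching the C–O bond, so R is kept, and the TBS ether tolerates Me3Al, zerovalent nickel and n-BuLi yet is removed together with the acetals in the last step.

Step 5
Reactants: 7 resorcinol
Product: 8 1,3-bis(methoxymethoxy)benzene
Conditions: MOMCl (2.5 equiv), iPr2NEt, CH2Cl2, 0 °C → rt
Reagents that add atoms: chloromethyl methyl ether, COCCl
Why: O-alkylation of both phenols with the activated chloromethyl ether is standard and installs the acetals that later direct both lithiations.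

Step 6
Reactants: 8 1,3-bis(methoxymethoxy)benzene
Product: 10 2,6-bis(methoxymethoxy)benzaldehyde, via aryllithium 9 (not isolated)
Conditions: n-BuLi (1.1 equiv), THF, 0 °C → rt; DMF, 0 °C; H2O
Reagents that add atoms: N,N-dimethylformamide, CN(C)C=O; n-butyllithium, [Li]CCCC (supplies the lithium of 9)
Why: In this directed ortho-metalation the C–H between the two acetal oxygens is the most acidic and doubly coordinated site, so lithiation is confined to the future C3', and formylation of the aryllithium with DMF brings in the future C1''.

Step 7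
Reactants: 10 2,6-bis(methoxymethoxy)benzaldehyde
Product: 11 [2,6-bis(methoxymethoxy)phenyl]methanol
Conditions: NaBH4, MeOH, 0 °C; H2O
Reagents that add atoms: none
Why: Borohydride reduction of an aromatic aldehyde is chemoselective and its basic medium does not harm the acetals.

Step 8
Reactants: 11 [2,6-bis(methoxymethoxy)phenyl]methanol
Product: 13 2-(chloromethyl)-1,3-bis(methoxymethoxy)benzene, via benzylic mesylate 12 (not isolated)
Conditions: MsCl (1.2 equiv), Et3N (1.5 equiv), CH2Cl2, 0 °C → rt; cold aq. NaHCO3 wash, used at once without chromatography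
Reagents that add atoms: methanesulfonyl chloride, CS(=O)(=O)Cl
Why: Mesylation under basic conditions is followed by in situ nucleophilic displacement of the very reactive electron-rich benzylic mesylate by the chloride formed in the flask, so the chloride is obtained without any acid that could cleave the acetals.

Step 9
Reactants: 6 (R)-tert-butyldimethyl[(2-methylhept-1-en-6-yn-3-yl)oxy]silane; 14 trimethylaluminium; 13 2-(chloromethyl)-1,3-bis(methoxymethoxy)benzene
Product: 16 2-[(2E,6R)-6-(tert-butyldimethylsilyloxy)-3,7-dimethylocta-2,7-dien-1-yl]-1,3-bis(methoxymethoxy)benzene, via alkenylalane 15 (not isolated)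
Conditions: (a) 14 (2.0 equiv), Cp2ZrCl2 (0.25 equiv), CH2Cl2, 0 °C → rt; volatiles and surplus 14 removed in vacuo, residue extracted into hexane and taken up in THF; (b) 13, NiCl2(PPh3)2 (5 mol %) pre-reduced with n-BuLi (10 mol %), THF, 0 °C → rt; aq. potassium sodium tartrate
Reagents that add atoms: trimethylaluminium 14, C[Al](C)C
Why: This is the Negishi zirconium-catalysed methylalumination of a 1-alkyne joined to a nickel-catalysed alkenylalane–benzylic chloride cross-coupling, a pairing established for alkoxy-substituted benzylic chlorides. A methylzirconocene cation paired with a chloroaluminate adds methyl and metal to the same face of the triple bond, methyl at the internal carbon (future C3'') and metal at the terminal one (future C2''), and zirconium–aluminium exchange releases (E)-alkenylalane 15 and returns the catalyst. Zerovalent nickel then inserts into the benzylic C–Cl bond of 13, the sp2 carbon passes from aluminium to nickel, and reductive elimination forms C1''–C2'' with retention, so the E geometry fixed in the carbometalation is carried into 16. No ring is closed and no stereocentre is made, and C6'', two methylene groups away from the nearest reacting carbon, keeps its R configuration under the TBS ether. The selectivities required are alkyne over the 1,1-disubstituted C7''=C8'' alkene, terminal placement of aluminium, and alkenyl rather than methyl transfer, and they rest on the inertness of 1,1-disubstituted alkenes to Cp2ZrCl2/Me3Al, the steric bias of a 1-alkyne, and removal of surplus 14 before the coupling. The benzylic partner has no β-hydrogen, its two flanking oxygens fix the chain at C3' of ring A, and the change to THF damps the Lewis acidity of aluminium so that the MOM acetals should survive.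

Step 10
Reactants: 17 caffeic acid
Product: 18 (E)-3-(3,4-dihydroxyphenyl)-N-methoxy-N-methylprop-2-enamide
Conditions: MeNH(OMe)·HCl, EDC·HCl, HOBt, Et3N, DMF, 0 °C → rt
Reagents that add atoms: N,O-dimethylhydroxylamine hydrochloride, CNOC.Cl
Why: Carbodiimide/HOBt amide coupling favours the amine nucleophile over the free catechol hydroxyls, as is usual for caffeic amides, and does not disturb the E alkene.

Step 11
Reactants: 18 (E)-3-(3,4-dihydroxyphenyl)-N-methoxy-N-methylprop-2-enamide
Product: 19 (E)-3-[3,4-bis(methoxymethoxy)phenyl]-N-methoxy-N-methylprop-2-enamide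
Conditions: MOMCl (3 equiv), iPr2NEt, CH2Cl2, 0 °C → rt
Reagents that add atoms: chloromethyl methyl ether, COCCl
Why: O-alkylation of both catechol hydroxyls removes the acidic protons before the organolithium step and uses the same acetal as on ring A, so that one deprotection serves all.

Step 12
Reactants: 16 2-[(2E,6R)-6-(tert-butyldimethylsilyloxy)-3,7-dimethylocta-2,7-dien-1-yl]-1,3-bis(methoxymethoxy)benzene; 19 (E)-3-[3,4-bis(methoxymethoxy)phenyl]-N-methoxy-N-methylprop-2-enamide
Product: 21 (E)-1-{3-[(2E,6R)-6-(tert-butyldimethylsilyloxy)-3,7-dimethylocta-2,7-dien-1-yl]-2,4-bis(methoxymethoxy)phenyl}-3-[3,4-bis(methoxymethoxy)phenyl]prop-2-en-1-one, via aryllithium 20 (not isolated)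
Conditions: n-BuLi (1.1 equiv), THF, −20 → 0 °C; 19 in THF, −78 → −20 °C; AcOH in THF, −78 °C
Reagents that add atoms: n-butyllithium, [Li]CCCC (supplies the lithium of 20)
Why: In this directed ortho-metalation followed by Weinreb ketone synthesis the acetal oxygens guide n-BuLi to the ring C–H beside an OMOM group (the two such positions are equivalent, so only C1' can result), and the hard aryllithium adds 1,2 to the cinnamoyl Weinreb amide, where chelation stops the reaction at the ketone stage and the E alkene is retained.

Step 13
Reactants: 21 (E)-1-{3-[(2E,6R)-6-(tert-butyldimethylsilyloxy)-3,7-dimethylocta-2,7-dien-1-yl]-2,4-bis(methoxymethoxy)phenyl}-3-[3,4-bis(methoxymethoxy)phenyl]prop-2-en-1-one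
Product: 22 (E)-1-{2,4-dihydroxy-3-[(2E,6R)-6-hydroxy-3,7-dimethylocta-2,7-dien-1-yl]phenyl}-3-(3,4-dihydroxyphenyl)prop-2-en-1-one
Conditions: 3 M aq. HCl, MeOH (degassed), argon, rt → 40 °C
Reagents that add atoms: none
Why: Acid-catalysed hydrolysis of aryl MOM acetals and of a secondary TBS ether is the usual closing step for prenylated and geranylated chalcones, and dilute acid at low temperature is chosen so that no alkene is protonated, the C6''–O bond does not ionise (R is kept), and the hydrogen-bonded 2'-hydroxychalcone does not close to the flavanone.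

Compound list
1 | pent-4-ynoic acid | C#CCCC(=O)O | starting material
2 | N-methoxy-N-methylpent-4-ynamide | C#CCCC(=O)N(C)OC | intermediate
3 | isopropenylmagnesium bromide | C=C(C)[Mg]Br | starting material
4 | 2-methylhept-1-en-6-yn-3-one | C=C(C)C(=O)CCC#C | intermediate
5 | (R)-2-methylhept-1-en-6-yn-3-ol | C=C(C)[C@H](O)CCC#C | intermediate
6 | (R)-tert-butyldimethyl[(2-methylhept-1-en-6-yn-3-yl)oxy]silane | C=C(C)[C@H](O[Si](C)(C)C(C)(C)C)CCC#C | intermediate
7 | resorcinol | Oc1cccc(O)c1 | starting material
8 | 1,3-bis(methoxymethoxy)benzene | COCOc1cccc(OCOC)c1 | intermediate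
9 | [2,6-bis(methoxymethoxy)phenyl]lithium (not isolated) | [Li]c1c(OCOC)cccc1OCOC | intermediate
10 | 2,6-bis(methoxymethoxy)benzaldehyde | O=Cc1c(OCOC)cccc1OCOC | intermediate
11 | [2,6-bis(methoxymethoxy)phenyl]methanol | OCc1c(OCOC)cccc1OCOC | intermediate
12 | 2,6-bis(methoxymethoxy)benzyl methanesulfonate (not isolated) | CS(=O)(=O)OCc1c(OCOC)cccc1OCOC | intermediate
13 | 2-(chloromethyl)-1,3-bis(methoxymethoxy)benzene | ClCc1c(OCOC)cccc1OCOC | intermediate
14 | trimethylaluminium | C[Al](C)C | starting material
15 | [(1E,5R)-5-(tert-butyldimethylsilyloxy)-2,6-dimethylhepta-1,6-dien-1-yl]dimethylalane (not isolated) | C=C(C)[C@H](O[Si](C)(C)C(C)(C)C)CC/C(C)=C/[Al](C)C | intermediate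
16 | 2-[(2E,6R)-6-(tert-butyldimethylsilyloxy)-3,7-dimethylocta-2,7-dien-1-yl]-1,3-bis(methoxymethoxy)benzene | C=C(C)[C@H](O[Si](C)(C)C(C)(C)C)CC/C(C)=C/Cc1c(OCOC)cccc1OCOC | intermediate
17 | caffeic acid, (E)-3-(3,4-dihydroxyphenyl)prop-2-enoic acid | O=C(O)/C=C/c1ccc(O)c(O)c1 | starting material
18 | (E)-3-(3,4-dihydroxyphenyl)-N-methoxy-N-methylprop-2-enamide | CON(C)C(=O)/C=C/c1ccc(O)c(O)c1 | intermediate
19 | (E)-3-[3,4-bis(methoxymethoxy)phenyl]-N-methoxy-N-methylprop-2-enamide | CON(C)C(=O)/C=C/c1ccc(OCOC)c(OCOC)c1 | intermediate
20 | {3-[(2E,6R)-6-(tert-butyldimethylsilyloxy)-3,7-dimethylocta-2,7-dien-1-yl]-2,4-bis(methoxymethoxy)phenyl}lithium (not isolated) | C=C(C)[C@H](O[Si](C)(C)C(C)(C)C)CC/C(C)=C/Cc1c(OCOC)ccc([Li])c1OCOC | intermediate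
21 | (E)-1-{3-[(2E,6R)-6-(tert-butyldimethylsilyloxy)-3,7-dimethylocta-2,7-dien-1-yl]-2,4-bis(methoxymethoxy)phenyl}-3-[3,4-bis(methoxymethoxy)phenyl]prop-2-en-1-one | C=C(C)[C@H](O[Si](C)(C)C(C)(C)C)CC/C(C)=C/Cc1c(OCOC)ccc(C(=O)/C=C/c2ccc(OCOC)c(OCOC)c2)c1OCOC | intermediate
22 | (E)-1-{2,4-dihydroxy-3-[(2E,6R)-6-hydroxy-3,7-dimethylocta-2,7-dien-1-yl]phenyl}-3-(3,4-dihydroxyphenyl)prop-2-en-1-one | C=C(C)[C@H](O)CC/C(C)=C/Cc1c(O)ccc(C(=O)/C=C/c2ccc(O)c(O)c2)c1O | target

Total step count: 13.
Longest linear sequence: 7 steps (steps 1–4, 9, 12, 13). The resorcinol branch (steps 5–8, 9, 12, 13) is equally long.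

Steps most likely to fail

Step 12. n-BuLi may remove a proton from the C1'' methylene, which is both benzylic and allylic, instead of the ring C–H next to the acetal. The consequences would be alkene migration or acylation in the chain. Conjugate addition to the unsaturated amide is a lesser concern.

The fallback replaces C–H lithiation of the chain-bearing arene by bromine–lithium exchange. It sets out from 11.
- Two equivalents of n-BuLi (THF, 0 °C) give lithium [3-lithio-2,6-bis(methoxymethoxy)phenyl]methanolate F1, because both positions next to the alkoxide arm are blocked and only the C–H beside an acetal remains.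
- BrCF2CF2Br followed by water gives [3-bromo-2,6-bis(methoxymethoxy)phenyl]methanol F2.
- MsCl/Et3N leads through 3-bromo-2,6-bis(methoxymethoxy)benzyl methanesulfonate F3 to 1-bromo-3-(chloromethyl)-2,4-bis(methoxymethoxy)benzene F4.
- Alkenylalane 15 is coupled with F4 under Pd(PPh3)4 in THF at room temperature. There the benzylic C–Cl bond should add to zerovalent palladium well before an electron-rich aryl C–Br bond, giving 1-bromo-3-[(2E,6R)-6-(tert-butyldimethylsilyloxy)-3,7-dimethylocta-2,7-dien-1-yl]-2,4-bis(methoxymethoxy)benzene F5.
- t-BuLi (2 equiv, −78 °C) then produces aryllithium 20 by halogen exchange, which outruns any deprotonation.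

The route is rejoined at 20 and continues to 21.

Step 13. Several acid-driven processes may compete with acetal hydrolysis:
- addition of the C2' or C4' phenol to the C2''=C3'' alkene (chroman closure)
- isomerisation of the 2'-hydroxychalcone to the flavanone
- ionisation or allylic transposition at C6'' with erosion of configuration
- air oxidation of the free catechol

The fallback avoids Brønsted acid by exchanging the acetals for silyl ethers and finishing with fluoride. It sets out from 21. TMSOTf and 2,2'-bipyridyl in MeCN (0 °C → rt) convert the four aryl MOM ethers into (E)-1-{3-[(2E,6R)-6-(tert-butyldimethylsilyloxy)-3,7-dimethylocta-2,7-dien-1-yl]-2,4-bis(trimethylsilyloxy)phenyl}-3-[3,4-bis(trimethylsilyloxy)phenyl]prop-2-en-1-one F6. HF·pyridine buffered with pyridine in THF (0 °C) then removes all five silyl groups. The route is rejoined at 22.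

Step 9. Aluminium Lewis acids may ionise the electron-rich benzylic chloride before nickel reaches it. A neighbouring acetal oxygen could then capture the cation with loss of that protecting group. Methyl transfer from residual 14 and reductive dimerisation of the benzylic partner are further drains.

The fallback forms the same two bonds in separate operations and keeps aluminium away from the acetals. It sets out from 15 and 13.
- Alkenylalane 15 is quenched with I2 (THF, −30 → 0 °C) to give (R,E)-tert-butyl[(7-iodo-2,6-dimethylhepta-1,6-dien-3-yl)oxy]dimethylsilane F7, with retention of geometry.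
- Freshly made 13 is stirred with Zn dust and LiCl in THF to give [2,6-bis(methoxymethoxy)benzyl]zinc chloride F8. As a nucleophile this is no longer prone to ionisation.
- Negishi coupling of F7 with F8 under Pd(PPh3)4 (THF, rt) forms C1''–C2''.

The route is rejoined at 16.

Further compounds
F1 | step 12 | lithium [3-lithio-2,6-bis(methoxymethoxy)phenyl]methanolate | [Li]OCc1c(OCOC)ccc([Li])c1OCOC
F2 | step 12 | [3-bromo-2,6-bis(methoxymethoxy)phenyl]methanol | OCc1c(OCOC)ccc(Br)c1OCOC
F3 | step 12 | 3-bromo-2,6-bis(methoxymethoxy)benzyl methanesulfonate | CS(=O)(=O)OCc1c(OCOC)ccc(Br)c1OCOC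
F4 | step 12 | 1-bromo-3-(chloromethyl)-2,4-bis(methoxymethoxy)benzene | ClCc1c(OCOC)ccc(Br)c1OCOC
F5 | step 12 | 1-bromo-3-[(2E,6R)-6-(tert-butyldimethylsilyloxy)-3,7-dimethylocta-2,7-dien-1-yl]-2,4-bis(methoxymethoxy)benzene | C=C(C)[C@H](O[Si](C)(C)C(C)(C)C)CC/C(C)=C/Cc1c(OCOC)ccc(Br)c1OCOC
F6 | step 13 | (E)-1-{3-[(2E,6R)-6-(tert-butyldimethylsilyloxy)-3,7-dimethylocta-2,7-dien-1-yl]-2,4-bis(trimethylsilyloxy)phenyl}-3-[3,4-bis(trimethylsilyloxy)phenyl]prop-2-en-1-one | C=C(C)[C@H](O[Si](C)(C)C(C)(C)C)CC/C(C)=C/Cc1c(O[Si](C)(C)C)ccc(C(=O)/C=C/c2ccc(O[Si](C)(C)C)c(O[Si](C)(C)C)c2)c1O[Si](C)(C)C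
F7 | step 9 | (R,E)-tert-butyl[(7-iodo-2,6-dimethylhepta-1,6-dien-3-yl)oxy]dimethylsilane | C=C(C)[C@H](O[Si](C)(C)C(C)(C)C)CC/C(C)=C/I
F8 | step 9 | [2,6-bis(methoxymethoxy)benzyl]zinc chloride | Cl[Zn]Cc1c(OCOC)cccc1OCOC
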